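Retrosynthetic cuts, in this order: (a) the bond between the ketone carbon and ring A (the trioxygenated ring), giving a protecting-group-free pentaphenol and 3-(4-methoxyphenyl)propanenitrile; (b) the bond between ring A and C-1 of the 1,4-diaryl-2,3-dimethylbutane chain (C-1 is the carbon on ring A), giving phloroglucinol and a benzylic carbinol; (c) the C-1–aryl and C-4–aryl bonds, both to one aryl Grignard reagent; (d) the C-2–C-3 bond, to two molecules of a propionyl oxazolidinone.
Forward, the chain is joined C-2–C-3 first (oxidative enolate dimerisation, then reduction to a C2-symmetric diol), then C-4–aryl (cyclic sulfate opening), C-1–aryl (Grignard addition), C-1–ring A (Friedel–Crafts alkylation) and last ketone carbon–ring A; no ring is built, the four benzene rings are bought.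
C-2 and C-3 come from the (R)-4-benzyl oxazolidinone auxiliary in the dimerisation; because the dimer is C2-symmetric, each later mono-functionalisation gives a single compound. C-1 comes from 1,2-induction by C-2 when phloroglucinol adds to a planar benzylic cation, to which both carbinol epimers converge.
The last bond relies on ring A of the pentaphenol being a 2-alkylbenzene-1,3,5-triol: its two free carbons (C-4 and C-6), each flanked by two hydroxyl groups, are equivalent and are the only strongly nucleophilic arene carbons present. A nitrile/HCl electrophile should therefore acylate there once with all five phenols free; the nitrile carbon already has the ketone oxidation level, its iminium salt is a temporary deactivating group that water removes in the same flask, and the only O-methyl group of the target arrives after all deprotection.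

Key step: step 9

Remark: ring A = trioxygenated ring, ring B = anisole ring, ring C = hydroxyphenyl ring on C-1, ring D = hydroxyphenyl ring on C-4; carbinol 11 is carried as a mixture of C-1 epimers on purpose.

Step 1
Reactants: 1 (R)-4-benzyl-3-propanoyl-1,3-oxazolidin-2-one (two molecules)
Product: 3 (4R,4'R)-3,3'-[(2S,3S)-2,3-dimethylbutanedioyl]bis(4-benzyl-1,3-oxazolidin-2-one), via lithium (Z)-enolate 2 (not isolated)
Conditions: LiN(iPr)2 (1.1 equiv), THF, −78 °C; TiCl4 (1.1 equiv), −78 °C → rt
Reagents that add atoms: none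
Why: Oxidative homocoupling of an N-acyl oxazolidinone enolate: TiCl4 oxidises the chelated (Z)-enolate 2 by one electron and the two α-carbons join on the face opposite the 4-benzyl group of each auxiliary, so the (R)-auxiliary should set both new centres as S and give the C2-symmetric dimer, from which the minor unsymmetrical diastereomer can be removed by crystallisation.

Step 2
Reactants: 3 bis-imide
Product: 4 (2S,3S)-2,3-dimethylbutane-1,4-diol
Conditions: LiBH4 (3 equiv), H2O (2 equiv), Et2O, 0 °C → rt
Reagents that add atoms: none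
Why: Reductive cleavage of N-acyl oxazolidinones by LiBH4 (hydride attack at the exocyclic carbonyl) is standard, touches neither methyl-bearing centre and returns the auxiliary.

Step 3
Reactants: 4 (2S,3S)-2,3-dimethylbutane-1,4-diol
Product: 6 (5S,6S)-5,6-dimethyl-1,3,2-dioxathiepane 2,2-dioxide (cyclic sulfate), via cyclic sulfite 5 (not isolated)
Conditions: SOCl2, Et3N, CH2Cl2, 0 °C; then RuCl3·3H2O (1 mol %), NaIO4, MeCN/H2O, 0 °C
Reagents that add atoms: thionyl chloride, O=S(Cl)Cl; sodium periodate, [Na+].[O-]I(=O)(=O)=O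
Why: Standard two-stage cyclic sulfate synthesis (cyclic sulfite formation, then RuO4-catalysed oxidation by periodate), in which the C2 axis of 4 makes the two oxygen atoms equivalent, so one sulfite and one sulfate form and both CH2–O carbons are activated alike.

Step 4
Reactants: 6 cyclic sulfate; 7 [4-(benzyloxy)phenyl]magnesium bromide (commercial THF solution)
Product: 9 (2S,3R)-4-[4-(benzyloxy)phenyl]-2,3-dimethylbutan-1-ol, via bromomagnesium alkyl sulfate 8 (not isolated)
Conditions: 7 (1.5 equiv), Li2CuCl4 (5 mol %), THF, −30 °C → rt; then 20% aq H2SO4, Et2O, rt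
Reagents that add atoms: none
Why: Copper-catalysed SN2 opening of a cyclic sulfate by an aryl Grignard reagent: the two CH2–O carbons of 6 are homotopic and the monoalkyl sulfate anion 8 is inert to a second substitution, so exactly one aryl group enters, and acid hydrolysis of 8 (S–O cleavage) frees the alcohol without touching the stereocentres.

Step 5
Reactants: 9 (2S,3R)-4-[4-(benzyloxy)phenyl]-2,3-dimethylbutan-1-ol
Product: 10 (2S,3R)-4-[4-(benzyloxy)phenyl]-2,3-dimethylbutanal
Conditions: Dess–Martin periodinane (1.2 equiv), CH2Cl2, 0 °C → rt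
Reagents that add atoms: none
Why: Dess–Martin oxidation is neutral and fast, so the α-branched aldehyde should form without epimerisation at C-2 and is used crude.

Step 6
Reactants: 10 aldehyde; 7 [4-(benzyloxy)phenyl]magnesium bromide
Product: 11 (1RS,2S,3R)-1,4-bis[4-(benzyloxy)phenyl]-2,3-dimethylbutan-1-ol
Conditions: 7 (1.3 equiv), THF, −78 → 0 °C; then H2O
Reagents that add atoms: none
Why: Grignard 1,2-addition to an aldehyde at low temperature outruns enolisation, and the new carbinol centre C-1 may form as a mixture of epimers because step 7 ionises it.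

Step 7
Reactants: 11 benzylic carbinol; 12 phloroglucinol (benzene-1,3,5-triol, 5 equiv)
Product: 14 2-{(1R,2S,3R)-1,4-bis[4-(benzyloxy)phenyl]-2,3-dimethylbutyl}benzene-1,3,5-triol, via benzylic cation 13 (not isolated)
Conditions: BF3·OEt2 (20 mol %), 1,4-dioxane/CH2Cl2, 0 °C → rt
Reagents that add atoms: none
Why: Acid-catalysed SN1 Friedel–Crafts alkylation of phloroglucinol with loss of water from 11: both C-1 epimers of 11 ionise to the same 4-alkoxybenzylic cation 13, in which allylic 1,3-strain holds the C-2–H bond in the plane of the cation next to ring C, so the arene should add to the face that carries the C-2 methyl group, away from the branched C-3 chain, which corresponds to 1R; the three free carbons of 12 are equivalent, its excess suppresses double alkylation, and it should outrun ring closure onto ring D, whose ortho carbons are meta to the benzyloxy group.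

Step 8
Reactants: 14 bis-benzyl ether
Product: 15 2-[(1R,2S,3R)-1,4-bis(4-hydroxyphenyl)-2,3-dimethylbutyl]benzene-1,3,5-triol
Conditions: H2 (1 atm), 10% Pd/C, EtOAc/MeOH, rt
Reagents that add atoms: none
Why: Hydrogenolysis of aryl benzyl ethers over Pd/C is standard and leaves the diarylmethine bonds and the stereocentres alone; it is placed before the acylation so that the ketone never meets hydrogen and no benzyl chloride can form from the ethers under HCl/ZnCl2 and benzylate ring A.

Step 9
Reactants: 15 pentaphenol; 16 3-(4-methoxyphenyl)propanenitrile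
Product: 18 1-{3-[(1R,2S,3R)-1,4-bis(4-hydroxyphenyl)-2,3-dimethylbutyl]-2,4,6-trihydroxyphenyl}-3-(4-methoxyphenyl)propan-1-one (target), via ketiminium chloride 17 (not isolated)
Conditions: 16 (1.2 equiv), ZnCl2 (anhydrous), HCl (g), Et2O, 0 °C → rt; then H2O, 90 °C
Reagents that add atoms: water, O
Why: HCl and ZnCl2 turn nitrile 16 into an N-protonated nitrilium (imidoyl chloride) electrophile that attacks C-4 of ring A of 15 (equivalent to C-6), the Wheland intermediate re-aromatises, and the aryl ketiminium chloride 17 separates from ether and is hydrolysed by hot water to the ketone. The closest known reaction type is the Houben–Hoesch acylation of phloroglucinol and its C-alkyl derivatives with nitriles, the standard entry to 2',4',6'-trihydroxydihydrochalcones. No ring is closed and no stereocentre is formed; C-1, C-2 and C-3 carry no hydrogen next to a carbonyl group and are meant to pass unchanged. The step needs site selectivity among four benzene rings and between two ring A positions, C- over O-acylation and mono- over diacylation. Ring A secures the first three: its two free carbons are each ortho or para to three hydroxyl groups, far more nucleophilic than any carbon of rings C and D or of the anisole ring of 16, and they are interchanged by rotation about the ring A–C-1 bond, so only one C-acyl isomer can form. The iminium group of 17 deactivates ring A and 17 leaves the solution, which stops the reaction after one acylation.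

Compound list
1 | (R)-4-benzyl-3-propanoyl-1,3-oxazolidin-2-one | CCC(=O)N1[C@H](Cc2ccccc2)COC1=O | starting material
2 | lithium (Z)-enolate of 1 | C/C=C(\[O-])N1[C@H](Cc2ccccc2)COC1=O.[Li+] | intermediate
3 | (4R,4'R)-3,3'-[(2S,3S)-2,3-dimethylbutanedioyl]bis(4-benzyl-1,3-oxazolidin-2-one) | O=C([C@@H](C)[C@H](C)C(=O)N1[C@H](Cc2ccccc2)COC1=O)N1[C@H](Cc2ccccc2)COC1=O | intermediate
4 | (2S,3S)-2,3-dimethylbutane-1,4-diol | OC[C@@H](C)[C@H](C)CO | intermediate
5 | (5S,6S)-5,6-dimethyl-1,3,2-dioxathiepane 2-oxide (cyclic sulfite) | O=S1OC[C@@H](C)[C@H](C)CO1 | intermediate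
6 | (5S,6S)-5,6-dimethyl-1,3,2-dioxathiepane 2,2-dioxide (cyclic sulfate) | O=S1(=O)OC[C@@H](C)[C@H](C)CO1 | intermediate
7 | [4-(benzyloxy)phenyl]magnesium bromide | Br[Mg]c1ccc(OCc2ccccc2)cc1 | starting material
8 | bromomagnesium (2S,3R)-4-[4-(benzyloxy)phenyl]-2,3-dimethylbutyl sulfate | [O-]S(=O)(=O)OC[C@@H](C)[C@H](C)Cc1ccc(OCc2ccccc2)cc1.[Mg+2].[Br-] | intermediate
9 | (2S,3R)-4-[4-(benzyloxy)phenyl]-2,3-dimethylbutan-1-ol | OC[C@@H](C)[C@H](C)Cc1ccc(OCc2ccccc2)cc1 | intermediate
10 | (2S,3R)-4-[4-(benzyloxy)phenyl]-2,3-dimethylbutanal | O=C[C@@H](C)[C@H](C)Cc1ccc(OCc2ccccc2)cc1 | intermediate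
11 | (1RS,2S,3R)-1,4-bis[4-(benzyloxy)phenyl]-2,3-dimethylbutan-1-ol (both C-1 epimers) | OC(c1ccc(OCc2ccccc2)cc1)[C@@H](C)[C@H](C)Cc1ccc(OCc2ccccc2)cc1 | intermediate
12 | phloroglucinol (benzene-1,3,5-triol) | Oc1cc(O)cc(O)c1 | starting material
13 | benzylic cation of 11 (C-1 cationic, C-2 and C-3 as in 11) | [CH+](c1ccc(OCc2ccccc2)cc1)[C@@H](C)[C@H](C)Cc1ccc(OCc2ccccc2)cc1 | intermediate
14 | 2-{(1R,2S,3R)-1,4-bis[4-(benzyloxy)phenyl]-2,3-dimethylbutyl}benzene-1,3,5-triol | Oc1cc(O)c([C@@H](c2ccc(OCc3ccccc3)cc2)[C@@H](C)[C@H](C)Cc2ccc(OCc3ccccc3)cc2)c(O)c1 | intermediate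
15 | 2-[(1R,2S,3R)-1,4-bis(4-hydroxyphenyl)-2,3-dimethylbutyl]benzene-1,3,5-triol | Oc1cc(O)c([C@@H](c2ccc(O)cc2)[C@@H](C)[C@H](C)Cc2ccc(O)cc2)c(O)c1 | intermediate
16 | 3-(4-methoxyphenyl)propanenitrile | COc1ccc(CCC#N)cc1 | starting material
17 | ketiminium chloride of 18 (C=NH2+ in place of C=O) | COc1ccc(CCC(=[NH2+])c2c(O)cc(O)c([C@@H](c3ccc(O)cc3)[C@@H](C)[C@H](C)Cc3ccc(O)cc3)c2O)cc1.[Cl-] | intermediate
18 | 1-{3-[(1R,2S,3R)-1,4-bis(4-hydroxyphenyl)-2,3-dimethylbutyl]-2,4,6-trihydroxyphenyl}-3-(4-methoxyphenyl)propan-1-one | COc1ccc(CCC(=O)c2c(O)cc(O)c([C@@H](c3ccc(O)cc3)[C@@H](C)[C@H](C)Cc3ccc(O)cc3)c2O)cc1 | target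

Total step count: 9. Longest linear sequence: 9 steps (1 → 18); 7, 12 and 16 are bought.

Steps most likely to fail

Step 7. The arene may add to both faces of cation 13 with little preference, or 13 may lose the C-2 proton to a styrene whose re-protonation scrambles C-2. The fallback replaces substrate control through a free cation by catalyst control through a neutral quinone methide; it sets out from aldehyde 10 and comes back at pentaphenol 15. Aldehyde 10 is treated with {4-[(tert-butyldimethylsilyl)oxy]phenyl}magnesium bromide F1 (from commercial (4-bromophenoxy)(tert-butyl)dimethylsilane and Mg in THF) to give the silyl ether carbinol (1RS,2S,3R)-4-[4-(benzyloxy)phenyl]-1-{4-[(tert-butyldimethylsilyl)oxy]phenyl}-2,3-dimethylbutan-1-ol F2. Bu4NF (THF, 0 °C) frees the phenol to give 4-{(1RS,2S,3R)-4-[4-(benzyloxy)phenyl]-1-hydroxy-2,3-dimethylbutyl}phenol F3. With a BINOL-derived chiral phosphoric acid (TRIP, 5–10 mol %, CH2Cl2, molecular sieves, −20 °C) F3 should lose water to the hydrogen-bonded para-quinone methide 4-{(2S,3R)-4-[4-(benzyloxy)phenyl]-2,3-dimethylbutylidene}cyclohexa-2,5-dien-1-one F4. Phloroglucinol 12 then adds to F4 in 1,6-fashion under catalyst control (the catalyst enantiomer that reinforces the substrate bias is chosen by trial) to give 2-{(1R,2S,3R)-4-[4-(benzyloxy)phenyl]-1-(4-hydroxyphenyl)-2,3-dimethylbutyl}benzene-1,3,5-triol F5. Hydrogenolysis under the conditions of step 8 then gives 15.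

Step 9. Under HCl/ZnCl2 ring A of 15 may be protonated at the carbon that bears the side chain, so that the ring A–C-1 bond opens again (loss of configuration at C-1 and C-2, or loss of the side chain); O-imidoylation of the two monohydric phenols may also consume 16. The fallback makes the same bond first on the parent ring, after which the acyl group protects ring A against ipso-protonation; it sets out from 12, 16 and carbinol 11 and comes back at 18. The Houben–Hoesch reaction of 12 with 16 (ZnCl2, HCl, Et2O, 0 °C; then H2O, heat) should give, through 3-(4-methoxyphenyl)-1-(2,4,6-trihydroxyphenyl)propan-1-iminium chloride F6, the dihydrochalcone 1-(2,4,6-trihydroxyphenyl)-3-(4-methoxyphenyl)propan-1-one F7. F7 (in excess) is alkylated by 11 under the conditions of step 7 (through cation 13) at one of its two equivalent free ring carbons to give 1-{3-[(1R,2S,3R)-1,4-bis[4-(benzyloxy)phenyl]-2,3-dimethylbutyl]-2,4,6-trihydroxyphenyl}-3-(4-methoxyphenyl)propan-1-one F8. H2 over Pd/C (EtOAc/MeOH, rt) then gives 18.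

Step 4. Substitution at the β-branched CH2–O carbon of 6 may be slow, with attack of the Grignard reagent at sulfur or its homocoupling taking over. The fallback desymmetrises the diol stepwise by mono-protection instead of through a cyclic electrophile; it sets out from diol 4 and comes back at alcohol 9. NaH (1 equiv) then tert-butyldimethylsilyl chloride (THF) should give (2S,3S)-4-[(tert-butyldimethylsilyl)oxy]-2,3-dimethylbutan-1-ol F9. I2, PPh3 and imidazole (CH2Cl2) give tert-butyl{[(2S,3S)-4-iodo-2,3-dimethylbutyl]oxy}dimethylsilane F10. Iron-catalysed coupling with 7 (FeCl3 5 mol %, TMEDA, THF, 0 °C) gives {[(2S,3R)-4-[4-(benzyloxy)phenyl]-2,3-dimethylbutyl]oxy}(tert-butyl)dimethylsilane F11, and Bu4NF (THF) gives 9.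

Further compounds
F1 | step 7 | {4-[(tert-butyldimethylsilyl)oxy]phenyl}magnesium bromide | Br[Mg]c1ccc(O[Si](C)(C)C(C)(C)C)cc1
F2 | step 7 | (1RS,2S,3R)-4-[4-(benzyloxy)phenyl]-1-{4-[(tert-butyldimethylsilyl)oxy]phenyl}-2,3-dimethylbutan-1-ol | OC(c1ccc(O[Si](C)(C)C(C)(C)C)cc1)[C@@H](C)[C@H](C)Cc1ccc(OCc2ccccc2)cc1
F3 | step 7 | 4-{(1RS,2S,3R)-4-[4-(benzyloxy)phenyl]-1-hydroxy-2,3-dimethylbutyl}phenol | OC(c1ccc(O)cc1)[C@@H](C)[C@H](C)Cc1ccc(OCc2ccccc2)cc1
F4 | step 7 | 4-{(2S,3R)-4-[4-(benzyloxy)phenyl]-2,3-dimethylbutylidene}cyclohexa-2,5-dien-1-one | O=C1C=CC(=C[C@@H](C)[C@H](C)Cc2ccc(OCc3ccccc3)cc2)C=C1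
F5 | step 7 | 2-{(1R,2S,3R)-4-[4-(benzyloxy)phenyl]-1-(4-hydroxyphenyl)-2,3-dimethylbutyl}benzene-1,3,5-triol | Oc1cc(O)c([C@@H](c2ccc(O)cc2)[C@@H](C)[C@H](C)Cc2ccc(OCc3ccccc3)cc2)c(O)c1
F6 | step 9 | 3-(4-methoxyphenyl)-1-(2,4,6-trihydroxyphenyl)propan-1-iminium chloride | COc1ccc(CCC(=[NH2+])c2c(O)cc(O)cc2O)cc1.[Cl-]
F7 | step 9 | 1-(2,4,6-trihydroxyphenyl)-3-(4-methoxyphenyl)propan-1-one | COc1ccc(CCC(=O)c2c(O)cc(O)cc2O)cc1
F8 | step 9 | 1-{3-[(1R,2S,3R)-1,4-bis[4-(benzyloxy)phenyl]-2,3-dimethylbutyl]-2,4,6-trihydroxyphenyl}-3-(4-methoxyphenyl)propan-1-one | COc1ccc(CCC(=O)c2c(O)cc(O)c([C@@H](c3ccc(OCc4ccccc4)cc3)[C@@H](C)[C@H](C)Cc3ccc(OCc4ccccc4)cc3)c2O)cc1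
F9 | step 4 | (2S,3S)-4-[(tert-butyldimethylsilyl)oxy]-2,3-dimethylbutan-1-ol | OC[C@@H](C)[C@H](C)CO[Si](C)(C)C(C)(C)C
F10 | step 4 | tert-butyl{[(2S,3S)-4-iodo-2,3-dimethylbutyl]oxy}dimethylsilane | IC[C@@H](C)[C@H](C)CO[Si](C)(C)C(C)(C)C
F11 | step 4 | {[(2S,3R)-4-[4-(benzyloxy)phenyl]-2,3-dimethylbutyl]oxy}(tert-butyl)dimethylsilane | CC(C)(C)[Si](C)(C)OC[C@@H](C)[C@H](C)Cc1ccc(OCc2ccccc2)cc1
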